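## Analysis of the target

The target (21) is the (2S)-flavanone 6-geranylhesperetin. Ring A is a phloroglucinol-type benzene carrying O1, the 5- and 7-hydroxyls and the geranyl chain at C6. Ring C is the dihydropyranone (O1, C2, C3, C4=O, C4a, C8a), and ring B is a 3-hydroxy-4-methoxyphenyl group on C2. C2 is the only stereocentre. It is benzylic, bound to O1 and β to the C4 carbonyl, so base can erase it by retro-oxa-Michael opening to the 2'-hydroxychalcone. The geranyl chain has an E alkene at C2'=C3' that must survive unchanged, and both of its alkenes add the flanking 5- and 7-hydroxyls under acid (chroman formation). The two hard points are placing geranyl at C6 and not C8, which differ only in their relation to O1, and setting C2 with no other stereocentre to relay from. The strategy rests on one feature: C2 is a CH carrying O1 and the electron-rich ring B, six atoms from C3 through C4, C4a, C8a and O1. Cutting C2–C3 therefore leaves an O1–CH2–aryl ether ortho to a two-carbon acyl unit, and a carbene at C3 can desymmetrise that prochiral CH2.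

## Retrosynthetic reasoning

**21 ⇐ 20 ⇐ 19 (protecting groups).** The three phenols are unmasked last. The O7 acetal of 20 is removed by brief acid, and the two silyl ethers of 19 (O5 and O3') by buffered fluoride before that. Fluoride goes first so that the acid step only has to cleave one acetal and the geranyl chain sees acid for the shortest time.

**19 ⇐ 18 (C2–C3, ring C, the stereocentre).** The C2–C3 bond is cut to the diazoketone 18, in which C3 is a diazo carbon and C2 is the CH2 of an O1–benzyl ether. This cut creates the ketone oxidation level, ring C and C2 in one neutral step, and it needs no chalcone, so the base-sensitive retro-oxa-Michael manifold is never entered. The forward reaction must choose one of two enantiotopic hydrogens and must prefer C–H insertion to attack on the O1 lone pair.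

**18 ⇐ 16 ⇐ 15 (C3–C4 and the acid level).** C3 comes from a one-carbon diazo reagent acylated by the acid chloride of 16, and 16 comes from aldehyde 15 by a chlorite oxidation. No strong base is used after the O5 silyl group is on, which avoids silyl migration to an enolate or alkoxide.

**15 ⇐ 14 ⇐ 13 (exchange of the O5 group).** A methoxymethyl acetal at O5 would sit ortho to the carbene and offer a second, more hydridic O–CH2–O group at the same six-atom distance. Insertion there would close the ring onto O5 and give a 2-methoxychromanone with geranyl at C8; that oxygen is also a ready ylide donor. The O5 acetal of 13 is therefore removed selectively, helped by the neighbouring aldehyde, to give 14. It is replaced in 15 by a tert-butyldimethylsilyl group, which has no C–H on the atom bound to oxygen. The O7 acetal is para to the acyl group, cannot reach the carbene, and stays.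

**13 ⇐ 9 + 12 (O1–CH2).** The benzyl ether is made by a Mitsunobu reaction between the single free phenol of salicylaldehyde 9 and benzylic alcohol 12. Alcohol 12 comes from isovanillin 10 through silyl ether 11. Forming the ether after the aldehyde is in place avoids having to formylate next to a benzylic ether, which would need an organolithium or an acidic electrophile.

**9 ⇐ 8 (C4–C4a).** The formyl carbon is introduced ortho to the free hydroxyl of phenol 8 by a magnesium-directed formylation. Phenol 8 is symmetric, with geranyl para to the hydroxyl and flanked by two identical acetals. Either ortho position therefore gives the same aldehyde, and the 6-geranyl (not 8-geranyl) pattern is fixed by symmetry.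

**8 ⇐ 7 ⇐ 3 + 4; 3 ⇐ 2 ⇐ 1 (C6–C1').** The geranyl C–C bond is cut between the two acetal-bearing carbons of 3, the position where two directing groups cooperate in ortho-metalation. The third oxygen, later O1, is held as a bulky triisopropylsilyl ether that neither directs nor reacts, and it is freed in 8. The E alkene is taken intact from geranyl bromide 4. Silyl ether 3 comes from phloroglucinol 1 by monosilylation (2) and double acetal formation.

## Alternatives that were turned down

**Alternative 1:** Ring A is built last. The disconnection cuts C4a–C5 and C8–C8a. A geranyl-substituted bis(silyloxy) diene A3 would add to the enantiopure sulfinyl dihydropyranone A2, and loss of a sulfenic acid and a silyl methyl ether would aromatise ring A to the 3'-O-silyl flavanone A1.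
- For: C2 is set early on a small pyranone by well-established asymmetric catalysis, the geranyl regiochemistry is written into the diene, and A1 is one desilylation from the target with no acid. On endgame length and on certainty of the stereocentre it is stronger than the chosen route.
- Against: A2 is a vinylogous ester whose reacting carbon carries the donor O1, so it is a poor 2π partner, and A3 is a hindered diene substituted at its central carbon. The heat or Lewis acid needed for cycloaddition and sulfoxide elimination can open the pyranone by β-elimination of O1 from C2 and erase the stereocentre. The adduct must also lose two groups in the right order next to a geranyl chain.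
- Comparison: the chosen route is longer but puts its only uncertain event in an intramolecular step of a known reaction class, on a precursor made by unambiguous reactions.

**Alternative 2:** Ring C is made by a hetero-Diels–Alder reaction. The disconnection cuts C3–C4 and O1–C2. Salicylaldehyde 9, an orthoformate and a chiral BINOL-derived phosphoric acid would give a 4-methoxy ortho-quinone methide that adds styrene A5 to give the (2S,4S)-4-methoxyflavan A4.
- For: it is convergent, starts from the same aldehyde 9 and closes ring C with two bonds in one step. It reaches ring C in fewer steps than the chosen route.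
- Against: the electrophile is generated with acid beside two aryl acetals, one of them ortho to the reacting carbon. The geranyl alkenes are about as nucleophilic as the styrene. The aldehyde carbon is flanked by two ortho substituents. The C4 stereocentre is made only to be destroyed, and oxidising C4 to the ketone has to spare C2–H, which is itself a doubly activated benzylic ether position.
- Comparison: the chosen route delivers the C4 ketone directly and keeps acid away from the ring-forming step.

**Alternative 3:** An aryne annulation. The disconnection cuts O1–C8a and C4–C4a. A fluoride source would unmask the aryne from silyl triflate A7, the alkoxide of the (S)-β-hydroxy ester A8 would add at C8a, and the aryl anion at C4a would acylate on the ester to give the tris(methoxymethyl) flavanone A6.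
- For: it is the most convergent plan, metal-free, with C2 bought by reliable asymmetric synthesis of A8. The regiochemistry of the aryne is favourable, because the acetal oxygen at C5 directs the nucleophile to C8a. On these points it is stronger than the chosen route.
- Against: the benzylic alkoxide of A8 can undergo retro-aldol cleavage or dehydration to the cinnamate under the basic fluoride conditions, which removes the stereocentre. The aryl anion must find the ester carbonyl before it is quenched by the acidic CH2 next to that ester. A7 needs an ortho-halogenation and silyl transfer on a ring that already carries the geranyl alkenes, so it is no shorter to make than 18.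
- Comparison: the chosen route closes the ring from a neutral species within one molecule, and every step before it has a single possible regiochemical outcome.

Key step: step 13

## Route

Geranyl means (2E)-3,7-dimethylocta-2,6-dien-1-yl throughout.

The route is written for the enantiomer of Rh2(PTTL)4 that delivers the 2S configuration.

Step 1
Reactants: 1 phloroglucinol (benzene-1,3,5-triol, anhydrous)
Product: 2 5-{[tri(propan-2-yl)silyl]oxy}benzene-1,3-diol
Conditions: 1 (3 equiv), TIPSCl (1 equiv), imidazole, DMF, 0 °C → rt; excess 1 washed out with water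
Reagents that add atoms: chlorotri(propan-2-yl)silane, CC(C)[Si](Cl)(C(C)C)C(C)C
Why: Monosilylation of a threefold-symmetric triol through the N-silylimidazolium species; the threefold excess of the cheap, water-soluble triol keeps double silylation low.

Step 2
Reactants: 2 5-{[tri(propan-2-yl)silyl]oxy}benzene-1,3-diol
Product: 3 [3,5-bis(methoxymethoxy)phenoxy]tri(propan-2-yl)silane
Conditions: MOMCl, iPr2NEt, CH2Cl2, 0 °C → rt
Reagents that add atoms: chloromethyl methyl ether, COCCl
Why: O-Alkylation of both phenols with the chloromethyl ether under a non-nucleophilic amine base, which leaves the aryl silyl ether in place.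

Step 3
Reactants: 3 [3,5-bis(methoxymethoxy)phenoxy]tri(propan-2-yl)silane; 4 geranyl bromide
Product: 7 {4-geranyl-3,5-bis(methoxymethoxy)phenoxy}tri(propan-2-yl)silane, via aryllithium 5 (not isolated), via arylcopper 6 (not isolated)
Conditions: n-BuLi, THF, 0 °C; CuBr·SMe2, −40 °C; 4, −40 °C → rt
Reagents that add atoms: none
Why: Directed ortho-metalation at the carbon between the two acetals, which both acidify and chelate, while the bulky silyl ether neither directs nor leaves room beside it; transmetalation to copper and SN2 alkylation at the primary carbon of 4 keep the E alkene. Because 3 is symmetric, geranyl can only end up para to the silyloxy oxygen, which is C6 of the flavanone.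

Step 4
Reactants: 7 {4-geranyl-3,5-bis(methoxymethoxy)phenoxy}tri(propan-2-yl)silane
Product: 8 4-geranyl-3,5-bis(methoxymethoxy)phenol
Conditions: TBAF, AcOH, THF, 0 °C → rt
Reagents that add atoms: none
Why: Fluoride cleavage of the aryl silyl ether, buffered with acetic acid; acetals and alkenes are inert.

Step 5
Reactants: 8 4-geranyl-3,5-bis(methoxymethoxy)phenol
Product: 9 3-geranyl-6-hydroxy-2,4-bis(methoxymethoxy)benzaldehyde
Conditions: MgCl2, Et3N, (CH2O)n, THF, reflux
Reagents that add atoms: formaldehyde (as paraformaldehyde), C=O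
Why: Casnati–Skattebøl ortho-formylation: hydroxymethylation inside the magnesium phenoxide chelate, then hydride transfer to a second formaldehyde. The para position is blocked and the two ortho positions are equivalent, so one aldehyde forms; the basic medium spares acetals and alkenes.

Step 6
Reactants: 10 isovanillin (3-hydroxy-4-methoxybenzaldehyde)
Product: 11 4-methoxy-3-{[tri(propan-2-yl)silyl]oxy}benzaldehyde
Conditions: TIPSCl, imidazole, DMF, rt
Reagents that add atoms: chlorotri(propan-2-yl)silane, CC(C)[Si](Cl)(C(C)C)C(C)C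
Why: Standard silylation of a phenol; the triisopropylsilyl group is chosen because it must later survive dilute acid in step 9.

Step 7
Reactants: 11 4-methoxy-3-{[tri(propan-2-yl)silyl]oxy}benzaldehyde
Product: 12 (4-methoxy-3-{[tri(propan-2-yl)silyl]oxy}phenyl)methanol
Conditions: NaBH4, MeOH/THF, 0 °C
Reagents that add atoms: none
Why: Hydride reduction of the aldehyde; the hindered aryl silyl ether survives brief exposure at 0 °C.

Step 8
Reactants: 9 3-geranyl-6-hydroxy-2,4-bis(methoxymethoxy)benzaldehyde; 12 (4-methoxy-3-{[tri(propan-2-yl)silyl]oxy}phenyl)methanol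
Product: 13 3-geranyl-2,4-bis(methoxymethoxy)-6-[(4-methoxy-3-{[tri(propan-2-yl)silyl]oxy}phenyl)methoxy]benzaldehyde
Conditions: PPh3, DIAD, THF, 0 °C → rt
Reagents that add atoms: none
Why: Mitsunobu etherification: the phenol of 9, acidified by the ortho aldehyde, displaces the activated primary benzylic alcohol 12 under neutral conditions that leave acetals, silyl ether, aldehyde and alkenes alone. This forms the O1–CH2 bond.

Step 9
Reactants: 13 3-geranyl-2,4-bis(methoxymethoxy)-6-[(4-methoxy-3-{[tri(propan-2-yl)silyl]oxy}phenyl)methoxy]benzaldehyde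
Product: 14 3-geranyl-2-hydroxy-4-(methoxymethoxy)-6-[(4-methoxy-3-{[tri(propan-2-yl)silyl]oxy}phenyl)methoxy]benzaldehyde
Conditions: HCl (0.2 M in MeOH), THF, 0 °C → rt, stopped at full conversion of 13; NaHCO3 quench
Reagents that add atoms: none
Why: Acid-catalysed acetal exchange with methanol: the protonated aldehyde oxygen hydrogen-bonds to the neighbouring ether oxygen and passes the proton on, so the acetal ortho to the carbonyl cleaves faster than the para one. The benzyl ether at the other ortho position would have to ionise to a benzylic cation, which is slower than oxocarbenium formation from the acetal, and the triisopropylsilyl ether is stable to dilute acid at this temperature.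

Step 10
Reactants: 14 3-geranyl-2-hydroxy-4-(methoxymethoxy)-6-[(4-methoxy-3-{[tri(propan-2-yl)silyl]oxy}phenyl)methoxy]benzaldehyde
Product: 15 2-{[tert-butyl(dimethyl)silyl]oxy}-3-geranyl-4-(methoxymethoxy)-6-[(4-methoxy-3-{[tri(propan-2-yl)silyl]oxy}phenyl)methoxy]benzaldehyde
Conditions: TBSOTf, 2,6-lutidine, CH2Cl2, −78 → 0 °C
Reagents that add atoms: tert-butyl(dimethyl)silyl trifluoromethanesulfonate, CC(C)(C)[Si](C)(C)OS(=O)(=O)C(F)(F)F
Why: A hindered, hydrogen-bonded phenol needs the silyl triflate, and there is no enolisable carbonyl to interfere. The step puts at O5 a group with no C–H on the atom bound to oxygen, as the key step requires.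

Step 11
Reactants: 15 2-{[tert-butyl(dimethyl)silyl]oxy}-3-geranyl-4-(methoxymethoxy)-6-[(4-methoxy-3-{[tri(propan-2-yl)silyl]oxy}phenyl)methoxy]benzaldehyde
Product: 16 2-{[tert-butyl(dimethyl)silyl]oxy}-3-geranyl-4-(methoxymethoxy)-6-[(4-methoxy-3-{[tri(propan-2-yl)silyl]oxy}phenyl)methoxy]benzoic acid
Conditions: NaClO2, NaH2PO4, 2-methylbut-2-ene (large excess), t-BuOH/THF/H2O, 0 °C → rt
Reagents that add atoms: sodium chlorite, [Na+].[O-]Cl=O
Why: Pinnick oxidation: chlorous acid adds to the aldehyde and fragments to the acid. The large excess of the alkene scavenger takes up the hypochlorous acid before it can reach the geranyl alkenes or ring A.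

Step 12
Reactants: 16 2-{[tert-butyl(dimethyl)silyl]oxy}-3-geranyl-4-(methoxymethoxy)-6-[(4-methoxy-3-{[tri(propan-2-yl)silyl]oxy}phenyl)methoxy]benzoic acid
Product: 18 1-{2-{[tert-butyl(dimethyl)silyl]oxy}-3-geranyl-4-(methoxymethoxy)-6-[(4-methoxy-3-{[tri(propan-2-yl)silyl]oxy}phenyl)methoxy]phenyl}-2-diazoethan-1-one, via acid chloride 17 (not isolated)
Conditions: 1-chloro-N,N,2-trimethylprop-1-en-1-amine, CH2Cl2, 0 °C → rt; then CH2N2 (excess), Et2O, 0 °C
Reagents that add atoms: diazomethane, C=[N+]=[N-]
Why: The α-chloroenamine makes the acid chloride under neutral conditions, with no HCl to threaten the acetal or the benzyl ether. Acylation of diazomethane (first stage of the Arndt–Eistert sequence) follows, with the excess reagent removing HCl as chloromethane.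

Step 13
Reactants: 18 1-{2-{[tert-butyl(dimethyl)silyl]oxy}-3-geranyl-4-(methoxymethoxy)-6-[(4-methoxy-3-{[tri(propan-2-yl)silyl]oxy}phenyl)methoxy]phenyl}-2-diazoethan-1-one
Product: 19 (2S)-5-{[tert-butyl(dimethyl)silyl]oxy}-6-geranyl-7-(methoxymethoxy)-2-(4-methoxy-3-{[tri(propan-2-yl)silyl]oxy}phenyl)-2,3-dihydro-4H-chromen-4-one
Conditions: Rh2(PTTL)4 (dirhodium tetrakis[N-phthaloyl-tert-leucinate], divalent rhodium, 2 mol %) of the handedness that delivers 2S, CH2Cl2, 0 °C → rt, slow addition of 18 to 0.01 M
Reagents that add atoms: none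
Why: Loss of N2 from 18 at an axial site of the dirhodium core gives an electrophilic acyl carbene at C3, held over the O1–CH2 group because the doubly ortho-substituted acyl unit is twisted out of the plane of ring A. The carbene inserts into one of the two enantiotopic benzylic C–H bonds through a three-centre, hydride-transfer-like transition state in which positive charge at C2 is stabilised by the O1 lone pair and the para-methoxy group of ring B, forming C2–C3. Ring C closes as a six-membered ring by formal 1,6-insertion (cyclic transition state through C3, C4, C4a, C8a, O1 and C2), the usual 1,5-position being O1 itself. The closest known reaction type is the dirhodium-carboxylate-catalysed cyclisation of ortho-alkoxyaryl diazoketones to chroman-4-ones, which proceeds with asymmetric induction when the carboxylates are chiral. C2 is the only new stereocentre and is controlled by the catalyst alone: the four N-phthaloyl-tert-leucinate ligands wall the carbene into a chiral pocket that presents one of the two hydrogens, with ring B turned away from the phthalimide walls. Site selectivity is secured by the substrate, since O1–CH2 is the only C–H within reach: O5 carries a silyl group with no C–H on the atom bound to oxygen, the O7 acetal is para to the acyl group, and the geranyl chain is meta and could only be reached through a strained meta-bridged ring. Chemoselectivity against oxonium ylide formation with [1,2]-benzyl shift rests on the weak donor ability of an aryl ether oxygen that is conjugated to ring A and ortho to an acyl group, and on the strongly activated C–H bond; slow addition at high dilution suppresses carbene dimerisation and intermolecular cyclopropanation of the geranyl alkenes.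

Step 14
Reactants: 19 (2S)-5-{[tert-butyl(dimethyl)silyl]oxy}-6-geranyl-7-(methoxymethoxy)-2-(4-methoxy-3-{[tri(propan-2-yl)silyl]oxy}phenyl)-2,3-dihydro-4H-chromen-4-one
Product: 20 (2S)-6-geranyl-5-hydroxy-2-(3-hydroxy-4-methoxyphenyl)-7-(methoxymethoxy)-2,3-dihydro-4H-chromen-4-one
Conditions: TBAF, AcOH (1:1), THF, 0 °C → rt
Reagents that add atoms: none
Why: Fluoride cleaves both aryl silyl ethers; the acetic acid buffer keeps the medium non-basic, so C2 is not epimerised through retro-oxa-Michael opening.

Step 15
Reactants: 20 (2S)-6-geranyl-5-hydroxy-2-(3-hydroxy-4-methoxyphenyl)-7-(methoxymethoxy)-2,3-dihydro-4H-chromen-4-one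
Product: 21 (2S)-6-geranyl-5,7-dihydroxy-2-(3-hydroxy-4-methoxyphenyl)-2,3-dihydro-4H-chromen-4-one (target)
Conditions: HCl (3 M aq.), MeOH, 40 °C, short reaction time
Reagents that add atoms: none
Why: Acid-catalysed methanolysis of the one remaining aryl methoxymethyl acetal; a short exposure at moderate temperature limits addition of the phenols to the geranyl alkenes, and the flavanone does not ring-open under these conditions.

## Compound list

1 | phloroglucinol (benzene-1,3,5-triol) | Oc1cc(O)cc(O)c1 | starting material
2 | 5-{[tri(propan-2-yl)silyl]oxy}benzene-1,3-diol | Oc1cc(O)cc(O[Si](C(C)C)(C(C)C)C(C)C)c1 | intermediate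
3 | [3,5-bis(methoxymethoxy)phenoxy]tri(propan-2-yl)silane | COCOc1cc(OCOC)cc(O[Si](C(C)C)(C(C)C)C(C)C)c1 | intermediate
4 | geranyl bromide, (2E)-1-bromo-3,7-dimethylocta-2,6-diene | CC(C)=CCC/C(C)=C/CBr | starting material
5 | [2,6-bis(methoxymethoxy)-4-{[tri(propan-2-yl)silyl]oxy}phenyl]lithium | [Li]c1c(OCOC)cc(O[Si](C(C)C)(C(C)C)C(C)C)cc1OCOC | intermediate (not isolated)
6 | [2,6-bis(methoxymethoxy)-4-{[tri(propan-2-yl)silyl]oxy}phenyl]copper | [Cu]c1c(OCOC)cc(O[Si](C(C)C)(C(C)C)C(C)C)cc1OCOC | intermediate (not isolated)
7 | {4-[(2E)-3,7-dimethylocta-2,6-dien-1-yl]-3,5-bis(methoxymethoxy)phenoxy}tri(propan-2-yl)silane | COCOc1cc(O[Si](C(C)C)(C(C)C)C(C)C)cc(OCOC)c1C/C=C(\C)CCC=C(C)C | intermediate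
8 | 4-[(2E)-3,7-dimethylocta-2,6-dien-1-yl]-3,5-bis(methoxymethoxy)phenol | COCOc1cc(O)cc(OCOC)c1C/C=C(\C)CCC=C(C)C | intermediate
9 | 3-[(2E)-3,7-dimethylocta-2,6-dien-1-yl]-6-hydroxy-2,4-bis(methoxymethoxy)benzaldehyde | O=Cc1c(O)cc(OCOC)c(C/C=C(\C)CCC=C(C)C)c1OCOC | intermediate
10 | isovanillin (3-hydroxy-4-methoxybenzaldehyde) | COc1ccc(C=O)cc1O | starting material
11 | 4-methoxy-3-{[tri(propan-2-yl)silyl]oxy}benzaldehyde | COc1ccc(C=O)cc1O[Si](C(C)C)(C(C)C)C(C)C | intermediate
12 | (4-methoxy-3-{[tri(propan-2-yl)silyl]oxy}phenyl)methanol | COc1ccc(CO)cc1O[Si](C(C)C)(C(C)C)C(C)C | intermediate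
13 | 3-[(2E)-3,7-dimethylocta-2,6-dien-1-yl]-2,4-bis(methoxymethoxy)-6-[(4-methoxy-3-{[tri(propan-2-yl)silyl]oxy}phenyl)methoxy]benzaldehyde | O=Cc1c(OCc2ccc(OC)c(O[Si](C(C)C)(C(C)C)C(C)C)c2)cc(OCOC)c(C/C=C(\C)CCC=C(C)C)c1OCOC | intermediate
14 | 3-[(2E)-3,7-dimethylocta-2,6-dien-1-yl]-2-hydroxy-4-(methoxymethoxy)-6-[(4-methoxy-3-{[tri(propan-2-yl)silyl]oxy}phenyl)methoxy]benzaldehyde | O=Cc1c(OCc2ccc(OC)c(O[Si](C(C)C)(C(C)C)C(C)C)c2)cc(OCOC)c(C/C=C(\C)CCC=C(C)C)c1O | intermediate
15 | 2-{[tert-butyl(dimethyl)silyl]oxy}-3-[(2E)-3,7-dimethylocta-2,6-dien-1-yl]-4-(methoxymethoxy)-6-[(4-methoxy-3-{[tri(propan-2-yl)silyl]oxy}phenyl)methoxy]benzaldehyde | O=Cc1c(OCc2ccc(OC)c(O[Si](C(C)C)(C(C)C)C(C)C)c2)cc(OCOC)c(C/C=C(\C)CCC=C(C)C)c1O[Si](C)(C)C(C)(C)C | intermediate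
16 | 2-{[tert-butyl(dimethyl)silyl]oxy}-3-[(2E)-3,7-dimethylocta-2,6-dien-1-yl]-4-(methoxymethoxy)-6-[(4-methoxy-3-{[tri(propan-2-yl)silyl]oxy}phenyl)methoxy]benzoic acid | OC(=O)c1c(OCc2ccc(OC)c(O[Si](C(C)C)(C(C)C)C(C)C)c2)cc(OCOC)c(C/C=C(\C)CCC=C(C)C)c1O[Si](C)(C)C(C)(C)C | intermediate
17 | 2-{[tert-butyl(dimethyl)silyl]oxy}-3-[(2E)-3,7-dimethylocta-2,6-dien-1-yl]-4-(methoxymethoxy)-6-[(4-methoxy-3-{[tri(propan-2-yl)silyl]oxy}phenyl)methoxy]benzoyl chloride | ClC(=O)c1c(OCc2ccc(OC)c(O[Si](C(C)C)(C(C)C)C(C)C)c2)cc(OCOC)c(C/C=C(\C)CCC=C(C)C)c1O[Si](C)(C)C(C)(C)C | intermediate (not isolated)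
18 | 1-{2-{[tert-butyl(dimethyl)silyl]oxy}-3-[(2E)-3,7-dimethylocta-2,6-dien-1-yl]-4-(methoxymethoxy)-6-[(4-methoxy-3-{[tri(propan-2-yl)silyl]oxy}phenyl)methoxy]phenyl}-2-diazoethan-1-one | [N-]=[N+]=CC(=O)c1c(OCc2ccc(OC)c(O[Si](C(C)C)(C(C)C)C(C)C)c2)cc(OCOC)c(C/C=C(\C)CCC=C(C)C)c1O[Si](C)(C)C(C)(C)C | intermediate
19 | (2S)-5-{[tert-butyl(dimethyl)silyl]oxy}-6-[(2E)-3,7-dimethylocta-2,6-dien-1-yl]-7-(methoxymethoxy)-2-(4-methoxy-3-{[tri(propan-2-yl)silyl]oxy}phenyl)-2,3-dihydro-4H-chromen-4-one | COc1ccc([C@@H]2CC(=O)c3c(cc(OCOC)c(C/C=C(\C)CCC=C(C)C)c3O[Si](C)(C)C(C)(C)C)O2)cc1O[Si](C(C)C)(C(C)C)C(C)C | intermediate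
20 | (2S)-6-[(2E)-3,7-dimethylocta-2,6-dien-1-yl]-5-hydroxy-2-(3-hydroxy-4-methoxyphenyl)-7-(methoxymethoxy)-2,3-dihydro-4H-chromen-4-one | COc1ccc([C@@H]2CC(=O)c3c(cc(OCOC)c(C/C=C(\C)CCC=C(C)C)c3O)O2)cc1O | intermediate
21 | (2S)-6-[(2E)-3,7-dimethylocta-2,6-dien-1-yl]-5,7-dihydroxy-2-(3-hydroxy-4-methoxyphenyl)-2,3-dihydro-4H-chromen-4-one | COc1ccc([C@@H]2CC(=O)c3c(cc(O)c(C/C=C(\C)CCC=C(C)C)c3O)O2)cc1O | target

## Step count and least certain steps

Total: 15 steps. Longest linear sequence: 13 steps (steps 1–5 and 8–15, from phloroglucinol 1); steps 6 and 7 form the two-step branch from isovanillin 10.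

**Step 13 (key step).** The most likely failure is attack of the carbene on the O1 lone pair to give a five-membered oxonium ylide, followed by [1,2]-shift of the electron-rich benzyl group; this contracts the ring to a benzofuranone, and a para-methoxybenzyl group migrates well. The second is erosion of enantioselectivity if hydride transfer runs ahead of C–C bond formation, so that the catalyst pocket no longer controls the ring-closing event.
Fallback, leaving the route at 9 and rejoining it at 21: addition of HC≡CMgBr to salicylaldehyde 9 gives 1-[3-geranyl-6-hydroxy-2,4-bis(methoxymethoxy)phenyl]prop-2-yn-1-ol F1. MnO2 oxidises it to the ynone F2, which closes under amine catalysis, by 6-endo addition of the phenol, to 6-geranyl-5,7-bis(methoxymethoxy)-4H-chromen-4-one F3. Asymmetric 1,4-addition of [4-methoxy-3-(methoxymethoxy)phenyl]boronic acid F4, catalysed by [RhCl(C2H4)2]2 (monovalent rhodium) with a chiral diene or bisphosphine ligand of the antipode that gives 2S, is a known reaction of chromones and gives the (2S)-tris(methoxymethyl) flavanone F5. Acidic methanolysis as in step 15 then gives 21.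

**Step 9.** The most likely failure is loss of selectivity among three acid-labile sites: cleavage of the second acetal or ionisation of the para-methoxybenzyl-type ether, because the rate advantage of the ortho acetal is kinetic only.
Fallback, leaving at 9 and rejoining at 14: the order is changed. The ortho acetal of 9 is cleaved under chelation control with MgBr2·OEt2 before any benzyl ether is present, giving 3-geranyl-2,6-dihydroxy-4-(methoxymethoxy)benzaldehyde F6. A Mitsunobu reaction of F6 with 12 then alkylates the less hindered hydroxyl, the one not flanked by geranyl, to give 14.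

**Step 12.** The most likely failure is slow acylation of diazomethane by a doubly ortho-substituted, electron-rich acid chloride, with loss of the ortho silyl group or capture of the diazoketone by HCl during the longer reaction time.
Fallback, leaving at 15 and rejoining at 18: addition of MeMgBr to aldehyde 15 at −78 °C with a cold quench (to prevent silyl migration to the alkoxide) gives the secondary alcohol F7. Dess–Martin oxidation gives the methyl ketone F8. Detrifluoroacetylative diazo transfer (LiN(SiMe3)2 and 2,2,2-trifluoroethyl trifluoroacetate to the trifluoroacetylated diketone F9, then methanesulfonyl azide and Et3N) gives 18.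

**Step 15.** The most likely failure is acid-mediated addition of the freed 5- or 7-hydroxyl, or of methanol, to the geranyl alkenes while the last acetal is being cleaved, because a para-acyl aryl acetal needs more forcing acid than the ortho one.
Fallback, leaving at 19 and rejoining at 21: the acetal is removed first and without protic acid. Treatment of 19 with TMSOTf and 2,2'-bipyridyl converts the aryl acetal into a silyl ether that hydrolyses on aqueous work-up, giving the 7-hydroxy bis-silyl flavanone F10. Buffered fluoride as in step 14 then gives 21.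

## Further compounds

F1 | step 13 | 1-{3-[(2E)-3,7-dimethylocta-2,6-dien-1-yl]-6-hydroxy-2,4-bis(methoxymethoxy)phenyl}prop-2-yn-1-ol (racemic) | C#CC(O)c1c(O)cc(OCOC)c(C/C=C(\C)CCC=C(C)C)c1OCOC
F2 | step 13 | 1-{3-[(2E)-3,7-dimethylocta-2,6-dien-1-yl]-6-hydroxy-2,4-bis(methoxymethoxy)phenyl}prop-2-yn-1-one | C#CC(=O)c1c(O)cc(OCOC)c(C/C=C(\C)CCC=C(C)C)c1OCOC
F3 | step 13 | 6-[(2E)-3,7-dimethylocta-2,6-dien-1-yl]-5,7-bis(methoxymethoxy)-4H-chromen-4-one | O=c1ccoc2cc(OCOC)c(C/C=C(\C)CCC=C(C)C)c(OCOC)c12
F4 | step 13 | [4-methoxy-3-(methoxymethoxy)phenyl]boronic acid | COCOc1cc(B(O)O)ccc1OC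
F5 | step 13 | (2S)-6-[(2E)-3,7-dimethylocta-2,6-dien-1-yl]-5,7-bis(methoxymethoxy)-2-[4-methoxy-3-(methoxymethoxy)phenyl]-2,3-dihydro-4H-chromen-4-one | COc1ccc([C@@H]2CC(=O)c3c(cc(OCOC)c(C/C=C(\C)CCC=C(C)C)c3OCOC)O2)cc1OCOC
F6 | step 9 | 3-[(2E)-3,7-dimethylocta-2,6-dien-1-yl]-2,6-dihydroxy-4-(methoxymethoxy)benzaldehyde | O=Cc1c(O)cc(OCOC)c(C/C=C(\C)CCC=C(C)C)c1O
F7 | step 12 | 1-{2-{[tert-butyl(dimethyl)silyl]oxy}-3-[(2E)-3,7-dimethylocta-2,6-dien-1-yl]-4-(methoxymethoxy)-6-[(4-methoxy-3-{[tri(propan-2-yl)silyl]oxy}phenyl)methoxy]phenyl}ethan-1-ol (racemic) | CC(O)c1c(OCc2ccc(OC)c(O[Si](C(C)C)(C(C)C)C(C)C)c2)cc(OCOC)c(C/C=C(\C)CCC=C(C)C)c1O[Si](C)(C)C(C)(C)C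
F8 | step 12 | 1-{2-{[tert-butyl(dimethyl)silyl]oxy}-3-[(2E)-3,7-dimethylocta-2,6-dien-1-yl]-4-(methoxymethoxy)-6-[(4-methoxy-3-{[tri(propan-2-yl)silyl]oxy}phenyl)methoxy]phenyl}ethan-1-one | CC(=O)c1c(OCc2ccc(OC)c(O[Si](C(C)C)(C(C)C)C(C)C)c2)cc(OCOC)c(C/C=C(\C)CCC=C(C)C)c1O[Si](C)(C)C(C)(C)C
F9 | step 12 | 1-{2-{[tert-butyl(dimethyl)silyl]oxy}-3-[(2E)-3,7-dimethylocta-2,6-dien-1-yl]-4-(methoxymethoxy)-6-[(4-methoxy-3-{[tri(propan-2-yl)silyl]oxy}phenyl)methoxy]phenyl}-4,4,4-trifluorobutane-1,3-dione | FC(F)(F)C(=O)CC(=O)c1c(OCc2ccc(OC)c(O[Si](C(C)C)(C(C)C)C(C)C)c2)cc(OCOC)c(C/C=C(\C)CCC=C(C)C)c1O[Si](C)(C)C(C)(C)C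
F10 | step 15 | (2S)-5-{[tert-butyl(dimethyl)silyl]oxy}-6-[(2E)-3,7-dimethylocta-2,6-dien-1-yl]-7-hydroxy-2-(4-methoxy-3-{[tri(propan-2-yl)silyl]oxy}phenyl)-2,3-dihydro-4H-chromen-4-one | COc1ccc([C@@H]2CC(=O)c3c(cc(O)c(C/C=C(\C)CCC=C(C)C)c3O[Si](C)(C)C(C)(C)C)O2)cc1O[Si](C(C)C)(C(C)C)C(C)C
A1 | alternative 1 | (2S)-2-(3-{[tert-butyl(dimethyl)silyl]oxy}-4-methoxyphenyl)-6-[(2E)-3,7-dimethylocta-2,6-dien-1-yl]-5,7-dihydroxy-2,3-dihydro-4H-chromen-4-one | COc1ccc([C@@H]2CC(=O)c3c(cc(O)c(C/C=C(\C)CCC=C(C)C)c3O)O2)cc1O[Si](C)(C)C(C)(C)C
A2 | alternative 1 | (2S)-2-(3-{[tert-butyl(dimethyl)silyl]oxy}-4-methoxyphenyl)-5-(phenylsulfinyl)-2,3-dihydro-4H-pyran-4-one | COc1ccc([C@@H]2CC(=O)C(S(=O)c3ccccc3)=CO2)cc1O[Si](C)(C)C(C)(C)C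
A3 | alternative 1 | 2-[(2E)-3,7-dimethylocta-2,6-dien-1-yl]-1-methoxy-1,3-bis(trimethylsilyloxy)buta-1,3-diene | C=C(O[Si](C)(C)C)C(C/C=C(\C)CCC=C(C)C)=C(OC)O[Si](C)(C)C
A4 | alternative 2 | (2S,4S)-2-(3-{[tert-butyl(dimethyl)silyl]oxy}-4-methoxyphenyl)-6-[(2E)-3,7-dimethylocta-2,6-dien-1-yl]-4-methoxy-5,7-bis(methoxymethoxy)-3,4-dihydro-2H-chromene | COc1ccc([C@@H]2C[C@H](OC)c3c(cc(OCOC)c(C/C=C(\C)CCC=C(C)C)c3OCOC)O2)cc1O[Si](C)(C)C(C)(C)C
A5 | alternative 2 | tert-butyl(5-ethenyl-2-methoxyphenoxy)dimethylsilane | C=Cc1ccc(OC)c(O[Si](C)(C)C(C)(C)C)c1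
A6 | alternative 3 | (2S)-6-[(2E)-3,7-dimethylocta-2,6-dien-1-yl]-5,7-bis(methoxymethoxy)-2-[4-methoxy-3-(methoxymethoxy)phenyl]-2,3-dihydro-4H-chromen-4-one | COc1ccc([C@@H]2CC(=O)c3c(cc(OCOC)c(C/C=C(\C)CCC=C(C)C)c3OCOC)O2)cc1OCOC
A7 | alternative 3 | 4-[(2E)-3,7-dimethylocta-2,6-dien-1-yl]-3,5-bis(methoxymethoxy)-2-(trimethylsilyl)phenyl trifluoromethanesulfonate | C[Si](C)(C)c1c(OS(=O)(=O)C(F)(F)F)cc(OCOC)c(C/C=C(\C)CCC=C(C)C)c1OCOC
A8 | alternative 3 | methyl (3S)-3-hydroxy-3-[4-methoxy-3-(methoxymethoxy)phenyl]propanoate | COC(=O)C[C@H](O)c1ccc(OC)c(OCOC)c1
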